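The trap in an equal-charge flask was a single constant fitted through a whole run, since a good fit says nothing of whether the line bends beyond its last reading. I had these flasks and this question:

| flask | starting material | coupling partner | time |
|---|---|---|---|
| autumn | 0.120 M | 0.120 M |  |
| winter | 0.0480 M | 0.0480 M |  |
| midnight | 0.120 M | 0.240 M |  |
| dusk | 0.240 M | 0.120 M |  |
| dawn | 0.120 M | 0.120 M | 28 h |

- autumn run (time / h: [starting material] / M): 0.39: 0.1121; 1.2: 0.0975; 2.3: 0.0860; 3.6: 0.0768; 5.2: 0.0687; 6.9: 0.0631; 8.9: 0.0580; 11: 0.0524
- winter run (time / h: [starting material] / M): 0.39: 0.0461; 1.2: 0.0432; 2.3: 0.0398; 3.6: 0.0372; 5.2: 0.0325; 6.9: 0.0298; 8.9: 0.0275; 11: 0.0252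
- midnight run (time / h: [starting material] / M): 0.39: 0.1041; 1.2: 0.0854; 2.3: 0.0712; 3.6: 0.0613; 5.2: 0.0543; 6.9: 0.0477; 8.9: 0.0437; 11: 0.0395
- dusk run (time / h: [starting material] / M): 0.39: 0.2231; 1.2: 0.1998; 2.3: 0.1798; 3.6: 0.1654; 5.2: 0.1539; 6.9: 0.1428; 8.9: 0.1352; 11: 0.1284

(each reading ± 6 × 10⁻⁴ M)

- Overall: starting material + coupling partner -> target.
- Constant volume, constant temperature.
- "The second partner" is coupling partner.
- An order is taken over about fifteen percent of the charge, up and down.

* how the opening rate goes with [coupling partner] round the charge of the autumn run: the exponent of the rate at two percent of starting material gone to target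
* how the opening rate goes with [starting material] round the charge of the autumn run: the exponent of the rate at two percent of starting material gone to target (one fixed amount of target, the same in the runs compared)
* starting material in the dawn run at 28 h, as a share of the starting material charged

The bench rule for equal charges is second order: the reciprocal of c(starting material) climbs in a straight line with time, and its slope is the rate constant. I applied it to the autumn run. Over its first 1.2 h the slope was

k(open) = 1.60 M⁻¹ h⁻¹

and between the readings at 5.2 h and 11 h it was

k(tail) = 0.781 M⁻¹ h⁻¹

This is the tail constant, the late slope of the reciprocal of c(starting material) in the autumn run. It was about half of the opening slope, so the line bent.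

The border of the rule showed in a ratio of readings. The autumn run stood at 52.6% of its charge at 6.9 h, and the winter run reached 52.5% at 11 h. A second-order clock wants those times in the ratio of the charges, 2.50, but they stood at 1.59, which is less. So I used the closed form locally. The dawn run has the autumn charge, so I anchored it on the autumn reading at 11 h:

share left at 28 h = 1 / (c₀ × (1/c + k(tail) × (28 h − 11 h))) = 25.8%

I took this as the low side, because the slope had been falling.

The forecast, a separate reckoning, gave 27% (23.5% to 30.5%), with orders 0.94 (0.8 to 1.05) in coupling partner and 1.05 (0.9 to 1.2) in starting material. Its ground was that “the reaction slows faster than second order”.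

The steps behind the flask were these:

    starting material + coupling partner → target (1.562 M⁻¹ h⁻¹)
    target + coupling partner → side product (1.289 M⁻¹ h⁻¹)
    2 coupling partner → lost reagent (1.354 M⁻¹ h⁻¹)
    starting material → decomposed substrate (0.02282 h⁻¹)

The dawn run kept 27.6%, against the forecast's 27% and my 25.8%, and the orders came out 1.0 and 1.1. Carried to the winter run, with all starting material gone counted as target, the tail constant put target at a quarter of the charge at 8.90 h; that run reached it at 10.3 h, though its reading at 8.9 h already had 42.7% of its starting material gone. At the start of the dawn run coupling partner, the limiting reagent, went to target at 0.0225 M h⁻¹ and to lost reagent at 0.0390 M h⁻¹, and side product formed once target stood in the flask. Decomposition ran beside these steps, and from the autumn reading at 11 h to the dawn run at 28 h starting material fell on average at a first-order 0.0271 h⁻¹, against 0.0228 h⁻¹ for decomposition.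

The data stem from a simulated flask from invented constants, and the scatter is random.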